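1. At early times Tuesday's flask, with 0.30 mM of free catalyst, made target quickly: 9.3% of the starting material in the first 12.0 min.

| setting | Tuesday's | west | south | north-east |
|---|---|---|---|---|
| starting material | 41 mM | 41 mM | 41 mM | 41 mM |
| second substrate | 20.5 mM | 20.5 mM | 20.5 mM | 20.5 mM |
| reagent | 61.5 mM | 61.5 mM | 61.5 mM | 61.5 mM |
| free catalyst | 0.30 mM | 0.20 mM | 0.20 mM | 0.20 mM |
| temperature | 25 °C | 25 °C | 10 °C | 40 °C |
| remark | run made earlier |  |  |  |
| time |  | 4.0 h | 4.0 h | 4.0 h |

Tuesday's run (percent of the starting material charged): time / min: target / % = 4.00: 4.1; 12.0: 9.3; 20.0: 15.2; 30.0: 19.4; 50.0: 26.9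

(scatter of a reading: 0.3 percentage points)

- the analysis behind the earlier runs scatters by 0.3 percentage points, standard deviation
- the earlier runs do not show what temperature does; that part of a forecast is a guess
- no earlier run changes the charge of free catalyst; that part of a forecast is a guess

- the flask that comes out highest in amount of target, in percent of the starting material charged, or "all alike" when all lie within 1.5 percentage points (west / south / north-east / all alike)
- target at the end, in percent of the starting material charged, west
- target at the end, in percent of the starting material charged, south
- target at the end, in percent of the starting material charged, north-east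

2. Late in Tuesday's run the target rose by 7.5 percentage points in 20.0 min. So I read a rate that fell by a factor 2.07 between the middles of those spans, 34.0 min apart.

3. I treated this fall as pseudo-first-order. That gave 32.5 min at Tuesday's charge for the halving time τ, the time in which the rate drops by a factor of two. The target then approaches a ceiling, which Tuesday's last reading puts near 41.0% at 25 °C.

4. West has 0.20 mM of free catalyst. Guessing the rate proportional to that charge, it starts at a factor 0.667 of Tuesday's, and τ stretches to 48.7 min. In 4.0 h west passes 4.93 halvings, which slows its rate by a factor 30.5, so I reckoned 39.7% of target.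

5. That leaves west 1.3 points under my ceiling, so extra speed at 40 °C has that much to add unless the ceiling moves, and the runs do not show what temperature does to it. For south and north-east they give me no number of my own.

6. The forecast put north-east highest, with west at 42% (33% to 47%), south at 27% (16% to 37%) and north-east at 47% (37% to 50%). It reasoned “so the ceiling is about 50%”. My ceiling for west lay lower than its 50.

7. West gave 40.9%, south 24.1% and north-east 27.8%, so west came highest.

    starting material + free catalyst ⇌ catalyst intermediate A (K = 9.57 /M, k = 118 /M/min, Ea = 59.0 kJ/mol, ΔH = −60.0 kJ/mol)
    reagent + catalyst intermediate A ⇌ free catalyst + target (K = 1.59, k = 2570 /M/min, Ea = 45.0 kJ/mol, ΔH = −15.0 kJ/mol)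
    second substrate + free catalyst ⇌ catalyst intermediate B (K = 1980 /M, k = 196 /M/min, Ea = 44.0 kJ/mol, ΔH = −28.0 kJ/mol)
    reagent + catalyst intermediate B → free catalyst + second product (k = 2250 /M/min, Ea = 46.0 kJ/mol)
    starting material → decomposition product (k = 3.32 × 10⁻⁵ /min, Ea = 108 kJ/mol)
    target ⇌ isomer of the product (K = 0.190, k = 0.203 /min, Ea = 89.0 kJ/mol, ΔH = −41.0 kJ/mol)
    (constants at 40 °C)

8. West's τ of 48.7 min had reckoned 39.7% against the 40.9% found, and for the neighbour flask, west stopped at 2.5 h, it reckons 36.2% against 36.7% found. At 40.0 h south has climbed from 24.1% to 40.9% and west has moved from 40.9% to 42.2%, while north-east, lower than west, has gone from 27.8% at 4.0 h to 26.8%.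

The numbers in the tables are calculated on assumed constants.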